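**Assumption:** the target has no stereocentre (the C(CH3)2 carbon carries two identical methyl groups and the SMILES has no stereodescriptors), so it is achiral and needs no stereocontrol; it is made as the enol tautomer drawn.

**Unit shorthand:** Fil = butyrylfilicinic acid ring (ring 1); Phl = butyrylphloroglucinol ring bridged at C-3/C-5 (rings 2 to 5); MePhl = 3-methyl-butyrylphloroglucinol ring (ring 6). The target is Fil–CH2–Phl–CH2–Phl–CH2–Phl–CH2–Phl–CH2–MePhl.

## Retrosynthetic overview

1. Cut the central CH2 (between rings 3 and 4) into a Fil-capped trimer and a MePhl-capped trimer, joined by Mannich base / quinone methide alkylation.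
2. Each trimer comes from its end cap (as a Mannich base) plus the same symmetric dimer H-Phl–CH2–Phl-H, used in excess.
3. Key disconnection: both benzene rings of the dimer are traced back to a 3,3'-methylene-bridged bis(4-hydroxy-6-(2-oxopentyl)-2-pyrone); forward, a double Claisen recyclisation builds two carbocycles in one operation.
4. The bis-pyrone comes from formaldehyde and two pyrones; the pyrone comes from the dianion of triacetic acid lactone and methyl butanoate.
5. Ring order: rings 2/3 and 4/5 are made de novo, two at a time, in the key step; ring 1 (from phloroglucinol) and ring 6 (from methylphloroglucinol) are bought as carbocycles. Bridges 2–3 and 4–5 are set before ring formation, then 1–2 and 5–6, and 3–4 last.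

## Route

**Step 1**
Reactants: 1 4-hydroxy-6-methyl-2H-pyran-2-one (triacetic acid lactone, 2.0 equiv); 2 methyl butanoate (1.0 equiv)
Product: 3 4-hydroxy-6-(2-oxopentyl)-2H-pyran-2-one
Conditions: LiN(iPr)2 (4.2 equiv), THF, −78 → −20 °C; then 2, −78 → 0 °C; 2 M HCl
Reagents that add atoms: none
Why: LiN(iPr)2 turns 1 into its O,C-dianion, whose vinylogous carbanion at the 6-methyl group is C-acylated by the ester (Claisen-type condensation of a dianion), the second equivalent of dianion taking up the acidic proton of the product; no stereocentre is formed.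

**Step 2**
Reactants: 3 4-hydroxy-6-(2-oxopentyl)-2H-pyran-2-one (2 equiv)
Product: 4 3,3'-methylenebis[4-hydroxy-6-(2-oxopentyl)-2H-pyran-2-one]
Conditions: 37% aq. CH2O (0.52 equiv per 3), EtOH, 70 °C
Reagents that add atoms: formaldehyde, C=O
Why: Knoevenagel condensation of formaldehyde at the enolic C-3 of one pyrone followed by Michael addition of a second pyrone (the dicoumarol-type reaction) gives the methylene bis-pyrone, C-3 being the only strongly nucleophilic carbon of a 4-hydroxy-2-pyrone under neutral conditions; no stereocentre is formed.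

**Step 3 (key step)**
Reactants: 4 3,3'-methylenebis[4-hydroxy-6-(2-oxopentyl)-2H-pyran-2-one]
Product: 6 3,3'-methylenebis(2,4,6-trihydroxybutyrophenone) (dimer H-Phl–CH2–Phl-H), via bis(triketo ester) 5 (not isolated)
Conditions: Mg(OMe)2 (10 equiv), MeOH, reflux; then 1 M HCl, 0 °C
Reagents that add atoms: none
Why: Proposed new method: methoxide opens both lactones to the magnesium-chelated bis(triketo ester) 5, in which the C-4 methylene of each 3,5-dioxooctanoyl arm C-acylates the ester carbonyl (Claisen/Dieckmann-type condensation) and the cyclohexanetrione enolises to the acylphloroglucinol, so two benzene rings form in the same operation; the competing aldol mode would make the bridge-bearing carbon quaternary and cannot aromatise, which biases both halves to the Claisen mode; the closest known reaction type is the Mg(OMe)2 recyclisation of single 4-hydroxy-6-(2-oxoalkyl)-2-pyrones to acylphloroglucinols (biomimetic polyketide Claisen cyclisation); no stereocentre remains.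

**Step 4**
Reactants: 7 phloroglucinol (benzene-1,3,5-triol); 8 butanoyl chloride
Product: 9 1-(2,4,6-trihydroxyphenyl)butan-1-one
Conditions: AlCl3 (3.5 equiv), PhNO2/CH2Cl2, 0 → 40 °C; aq. HCl
Reagents that add atoms: none
Why: Friedel–Crafts acylation of the electron-rich triol stops at the mono-ketone because the chelated acyl group deactivates the ring; no stereocentre is formed.

**Step 5**
Reactants: 9 1-(2,4,6-trihydroxyphenyl)butan-1-one
Product: 10 butyrylfilicinic acid (2-butanoyl-3,5-dihydroxy-4,4-dimethylcyclohexa-2,5-dien-1-one)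
Conditions: NaOMe (3 equiv), MeI (2.5 equiv), MeOH, 0 °C → rt; aq. HCl
Reagents that add atoms: iodomethane, CI
Why: Two successive C-alkylations of the ambident phloroglucinolate at the same ring carbon give the dearomatised gem-dimethyl triketone (filicinic acid pattern), separated by chromatography from the 3-methyl and 3,5-dimethyl by-products; the quaternary carbon bears two identical methyl groups and is not a stereocentre.

**Step 6**
Reactants: 11 2-methylbenzene-1,3,5-triol (methylphloroglucinol); 8 butanoyl chloride
Product: 12 1-(2,4,6-trihydroxy-3-methylphenyl)butan-1-one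
Conditions: AlCl3 (3.5 equiv), PhNO2/CH2Cl2, 0 → 40 °C; aq. HCl
Reagents that add atoms: none
Why: Friedel–Crafts acylation at one of the two equivalent free ring positions gives a single mono-ketone that keeps exactly one nucleophilic C–H; no stereocentre is formed.

**Step 7**
Reactants: 10 butyrylfilicinic acid (1 equiv); 6 3,3'-methylenebis(2,4,6-trihydroxybutyrophenone) (3 equiv, excess recovered)
Product: 14 Fil–CH2–Phl–CH2–Phl-H trimer (ring 1 joined through CH2 to C-3 of a butyrylphloroglucinol ring whose C-5 is joined through CH2 to C-3 of a second butyrylphloroglucinol ring with C-5 free), via Mannich base 13 (not isolated)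
Conditions: CH2(NMe2)2 (1.0 equiv), CH2Cl2, 0 °C → rt, evaporate; then 6 (3 equiv), 1,4-dioxane, 60 °C, N2 sparge
Reagents that add atoms: bis(dimethylamino)methane, CN(C)CN(C)C
Why: Mannich aminomethylation of the only enolic C–H of 10 gives the β-amino triketone 13, which loses dimethylamine (E1cB) to an exocyclic methylene trione (quinone-methide-type acceptor) that is trapped by Michael/Friedel–Crafts C-alkylation at one of the two equivalent free positions of 6, the excess of 6 favouring mono-alkylation; no stereocentre is formed.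

**Step 8**
Reactants: 12 1-(2,4,6-trihydroxy-3-methylphenyl)butan-1-one (1 equiv); 6 3,3'-methylenebis(2,4,6-trihydroxybutyrophenone) (3 equiv, excess recovered)
Product: 16 H-Phl–CH2–Phl–CH2–MePhl trimer (ring 6 joined through CH2 to C-3 of a butyrylphloroglucinol ring whose C-5 is joined through CH2 to C-3 of a second butyrylphloroglucinol ring with C-5 free), via Mannich base 15 (not isolated)
Conditions: CH2(NMe2)2 (1.0 equiv), 1,4-dioxane, rt, evaporate; then 6 (3 equiv), 1,4-dioxane, 90 °C, N2 sparge
Reagents that add atoms: bis(dimethylamino)methane, CN(C)CN(C)C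
Why: Mannich reaction at the single free ring position of 12 gives the phenolic Mannich base 15, which on heating expels dimethylamine to a quinone methide that C-alkylates one free position of excess 6 (quinone methide Friedel–Crafts alkylation); no stereocentre is formed.

**Step 9**
Reactants: 16 H-Phl–CH2–Phl–CH2–MePhl trimer (1 equiv); 14 Fil–CH2–Phl–CH2–Phl-H trimer (1.1 equiv)
Product: 18 CNP0309827.0 (target hexamer), via Mannich base 17 (not isolated)
Conditions: CH2(NMe2)2 (1.0 equiv), 1,4-dioxane, rt, evaporate; then 14 (1.1 equiv), 1,4-dioxane, 90 °C, N2 sparge; Sephadex LH-20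
Reagents that add atoms: bis(dimethylamino)methane, CN(C)CN(C)C
Why: Each trimer has exactly one nucleophilic ring C–H, so Mannich activation of 16 at that position and thermal quinone methide formation from 17 leave the single free position of 14 as the only C-nucleophile, and the cross-coupling (quinone methide Friedel–Crafts alkylation) sets the last bridge between rings 3 and 4 without homodimers; no stereocentre is formed.

## Compound list

1 | 4-hydroxy-6-methyl-2H-pyran-2-one (triacetic acid lactone) | CC1=CC(O)=CC(=O)O1 | starting material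
2 | methyl butanoate | CCCC(=O)OC | starting material
3 | 4-hydroxy-6-(2-oxopentyl)-2H-pyran-2-one | CCCC(=O)CC1=CC(O)=CC(=O)O1 | intermediate
4 | 3,3'-methylenebis[4-hydroxy-6-(2-oxopentyl)-2H-pyran-2-one] | CCCC(=O)CC1=CC(O)=C(CC2=C(O)C=C(CC(=O)CCC)OC2=O)C(=O)O1 | intermediate
5 | dimethyl 2,4-bis(3,5-dioxooctanoyl)pentanedioate (bis(triketo ester), present as magnesium enolates; keto form drawn, both CH centres enolised and configurationally labile) | COC(=O)C(CC(C(=O)OC)C(=O)CC(=O)CC(=O)CCC)C(=O)CC(=O)CC(=O)CCC | intermediate (not isolated)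
6 | 3,3'-methylenebis(2,4,6-trihydroxybutyrophenone), dimer H-Phl–CH2–Phl-H | CCCC(=O)c1c(O)cc(O)c(Cc2c(O)cc(O)c(C(=O)CCC)c2O)c1O | intermediate
7 | phloroglucinol (benzene-1,3,5-triol) | Oc1cc(O)cc(O)c1 | starting material
8 | butanoyl chloride | CCCC(=O)Cl | starting material
9 | 1-(2,4,6-trihydroxyphenyl)butan-1-one | CCCC(=O)c1c(O)cc(O)cc1O | intermediate
10 | butyrylfilicinic acid (2-butanoyl-3,5-dihydroxy-4,4-dimethylcyclohexa-2,5-dien-1-one) | CCCC(=O)C1=C(O)C(C)(C)C(O)=CC1=O | intermediate
11 | 2-methylbenzene-1,3,5-triol (methylphloroglucinol) | Cc1c(O)cc(O)cc1O | starting material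
12 | 1-(2,4,6-trihydroxy-3-methylphenyl)butan-1-one | CCCC(=O)c1c(O)cc(O)c(C)c1O | intermediate
13 | 2-butanoyl-6-[(dimethylamino)methyl]-3,5-dihydroxy-4,4-dimethylcyclohexa-2,5-dien-1-one (Mannich base of 10) | CCCC(=O)C1=C(O)C(C)(C)C(O)=C(CN(C)C)C1=O | intermediate (not isolated)
14 | Fil–CH2–Phl–CH2–Phl-H trimer | CCCC(=O)C1=C(O)C(C)(C)C(O)=C(Cc2c(O)c(Cc3c(O)cc(O)c(C(=O)CCC)c3O)c(O)c(C(=O)CCC)c2O)C1=O | intermediate
15 | 1-{3-[(dimethylamino)methyl]-2,4,6-trihydroxy-5-methylphenyl}butan-1-one (Mannich base of 12) | CCCC(=O)c1c(O)c(C)c(O)c(CN(C)C)c1O | intermediate (not isolated)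
16 | H-Phl–CH2–Phl–CH2–MePhl trimer | CCCC(=O)c1c(O)cc(O)c(Cc2c(O)c(Cc3c(O)c(C)c(O)c(C(=O)CCC)c3O)c(O)c(C(=O)CCC)c2O)c1O | intermediate
17 | Mannich base of 16 (dimethylaminomethyl group at the free ring position of the terminal Phl ring) | CCCC(=O)c1c(O)c(CN(C)C)c(O)c(Cc2c(O)c(Cc3c(O)c(C)c(O)c(C(=O)CCC)c3O)c(O)c(C(=O)CCC)c2O)c1O | intermediate (not isolated)
18 | CNP0309827.0 (Fil–CH2–Phl–CH2–Phl–CH2–Phl–CH2–Phl–CH2–MePhl), achiral | CCCC(=O)C1=C(O)C(C)(C)C(O)=C(Cc2c(O)c(Cc3c(O)c(Cc4c(O)c(Cc5c(O)c(Cc6c(O)c(C)c(O)c(C(=O)CCC)c6O)c(O)c(C(=O)CCC)c5O)c(O)c(C(=O)CCC)c4O)c(O)c(C(=O)CCC)c3O)c(O)c(C(=O)CCC)c2O)C1=O | target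

## Summary

Total step count: 9.
Longest linear sequence: 5 steps (1 → 3 → 4 → 6 → 16 → 18; the branch through 14 is equally long).

**Three steps most likely to fail**

Step 3 (double recyclisation). The opened bis(triketo ester) may fragment by retro-Michael loss of the bridge, or only one half may close. The fallback sets out from pyrone 3 and comes back at dimer 6. The ring is closed first on the monomer: 3 with Mg(OMe)2 in MeOH gives 1-(2,4,6-trihydroxyphenyl)butan-1-one 9, the single-ring Claisen recyclisation. The bridge is made afterwards: 9 in fourfold excess with aqueous formaldehyde and dilute NaOH at 0 °C gives 6, and the excess 9 is recovered. This gives up the two-ring operation and bridges after ring formation instead of before. It makes no new compound (F0).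

Step 7 (mono-alkylation of the symmetric dimer; step 8 carries the same risk). Double capping of 6 and amine-promoted scrambling of the methylene bridge can erode the yield. The fallback sets out from 10 (through its Mannich base 13) and pyrone 3 and comes back at 14. It uses the pyrone as a latent ring with only one nucleophilic carbon, so no excess and no statistics are needed. Heating 13 with 3 in dioxane gives the Fil–CH2–pyrone dimer F1. Mg(OMe)2 recyclisation of its pyrone gives the Fil–CH2–Phl-H dimer F2, which now shows one new free ring position. Aminomethylation of F2 with CH2(NMe2)2 gives the Mannich base of the Fil–CH2–Phl dimer F3. Heating F3 with 3 gives the Fil–CH2–Phl–CH2–pyrone trimer F4, and a second Mg(OMe)2 recyclisation gives 14.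

Step 9 (trimer plus trimer coupling). The quinone methide from 17 is large and slow to be trapped, which gives time for retro-Mannich scrambling. The fallback sets out from 14 and comes back at 18; it moves the last bond formation to a small, reactive electrophile. Aminomethylation of 14 with CH2(NMe2)2 gives the Mannich base of the Fil-capped trimer F5. Heating F5 with excess 6 gives the Fil–CH2–(Phl–CH2)3–Phl-H pentamer F6, which has one free ring position. F6 is then capped with the Mannich base 15, made from 12 as in step 8, to give 18.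

## Further compounds

F0 | step 3 | none | none
F1 | step 7 | Fil–CH2–pyrone dimer (butyrylfilicinic acid ring joined through CH2 to C-3 of 4-hydroxy-6-(2-oxopentyl)-2H-pyran-2-one) | CCCC(=O)C1=C(O)C(C)(C)C(O)=C(CC2=C(O)C=C(CC(=O)CCC)OC2=O)C1=O
F2 | step 7 | Fil–CH2–Phl-H dimer | CCCC(=O)C1=C(O)C(C)(C)C(O)=C(Cc2c(O)cc(O)c(C(=O)CCC)c2O)C1=O
F3 | step 7 | Mannich base of the Fil–CH2–Phl dimer (dimethylaminomethyl group at the free ring position) | CCCC(=O)C1=C(O)C(C)(C)C(O)=C(Cc2c(O)c(CN(C)C)c(O)c(C(=O)CCC)c2O)C1=O
F4 | step 7 | Fil–CH2–Phl–CH2–pyrone trimer | CCCC(=O)C1=C(O)C(C)(C)C(O)=C(Cc2c(O)c(CC3=C(O)C=C(CC(=O)CCC)OC3=O)c(O)c(C(=O)CCC)c2O)C1=O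
F5 | step 9 | Mannich base of the Fil-capped trimer 14 (dimethylaminomethyl group at the free ring position) | CCCC(=O)C1=C(O)C(C)(C)C(O)=C(Cc2c(O)c(Cc3c(O)c(CN(C)C)c(O)c(C(=O)CCC)c3O)c(O)c(C(=O)CCC)c2O)C1=O
F6 | step 9 | Fil–CH2–(Phl–CH2)3–Phl-H pentamer | CCCC(=O)C1=C(O)C(C)(C)C(O)=C(Cc2c(O)c(Cc3c(O)c(Cc4c(O)c(Cc5c(O)cc(O)c(C(=O)CCC)c5O)c(O)c(C(=O)CCC)c4O)c(O)c(C(=O)CCC)c3O)c(O)c(C(=O)CCC)c2O)C1=O
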